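The trimer is cut at the interflavan bond between C4 of the pyran C-ring of the upper epicatechin gallate unit and C6 of the phloroglucinol A-ring of the middle unit. The key step ionises a 4β-alkoxy, 6,8-dibromo upper unit to its A-ring-stabilised C4 benzylic cation. This cation is trapped by a benzylated gallate dimer in which bromine occupies C8 of the middle and C6 of the lower A-ring. C6–H of the middle unit is then the only phloroglucinol C–H present. The rare 4→6 regiochemistry and the 4β configuration (trans to the C3 galloyloxy group) therefore arise in one operation. One hydrogenolysis then removes eighteen benzyl groups and four bromines.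

Key step: step 8

Remark: 1 and 8 are taken as the commercial natural enantiomers and 5 as the commercial acid. β denotes the face opposite to the C2 aryl group of a 2R flavan unit, so 4β is trans to the 3-oxygen of an epicatechin unit.

Step 1
Reactants: 1 (−)-epicatechin
Product: 2 5,7,3′,4′-tetra-O-benzyl-(−)-epicatechin
Conditions: BnBr (4.5 equiv), K2CO3 (5 equiv), DMF, 0 °C → rt, Ar
Reagents that add atoms: benzyl bromide BrCc1ccccc1
Why: Williamson ether synthesis that alkylates the four phenols only, because carbonate does not deprotonate the aliphatic 3-OH, while the anhydrous, oxygen-free medium should leave the C2 and C3 stereocentres untouched.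

Step 2
Reactants: 2 5,7,3′,4′-tetra-O-benzyl-(−)-epicatechin
Product: 4 4β-(2-ethoxyethoxy)-tetra-O-benzylepicatechin, via flavan-4-ylium ion 3 (not isolated)
Conditions: DDQ (2 equiv), 2-ethoxyethanol (10 equiv), CH2Cl2, rt
Reagents that add atoms: 2-ethoxyethanol CCOCCO
Why: DDQ benzylic C–H oxidation (hydride abstraction) at C4, the position conjugated with O1, 5-O and 7-O of the A-ring, gives cation 3, which the alcohol should capture from the β-face, anti to the α-oriented C2 aryl and C3 hydroxyl groups, setting C4 as 3,4-trans (4S).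

Step 3
Reactants: 4 4β-(2-ethoxyethoxy)-tetra-O-benzylepicatechin; 5 3,4,5-tris(benzyloxy)benzoic acid
Product: 6 4β-(2-ethoxyethoxy)-hepta-O-benzyl-epicatechin 3-O-gallate
Conditions: 5 (1.3 equiv), DCC (1.5 equiv), DMAP (0.2 equiv), CH2Cl2, 0 °C → rt
Reagents that add atoms: none
Why: Steglich esterification acylates the only free hydroxyl group at oxygen, so the C3–O bond and the C2, C3 and C4 configurations are untouched, and the acid-free medium should keep the labile C4 ether.

Step 4
Reactants: 6 4β-(2-ethoxyethoxy)-hepta-O-benzyl-epicatechin 3-O-gallate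
Product: 7 6,8-dibromo-4β-(2-ethoxyethoxy)-hepta-O-benzyl-epicatechin 3-O-gallate
Conditions: NBS (2.2 equiv), CH2Cl2, −45 °C → rt, dark
Reagents that add atoms: N-bromosuccinimide O=C1CCC(=O)N1Br
Why: Electrophilic aromatic bromination (SEAr) in which only the phloroglucinol-type A-ring is electron-rich enough to react, C8 first and C6 second, while the neutral medium should leave the acid-labile C4 ether and all stereocentres in place.

Step 5
Reactants: 8 (+)-catechin
Product: 9 5,7,3′,4′-tetra-O-benzyl-(+)-catechin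
Conditions: BnBr (4.5 equiv), K2CO3 (5 equiv), DMF, rt, Ar
Reagents that add atoms: benzyl bromide BrCc1ccccc1
Why: Williamson ether synthesis that alkylates the four phenols only, because carbonate does not deprotonate the aliphatic 3-OH, which stays free as the target requires.

Step 6
Reactants: 6 4β-(2-ethoxyethoxy)-hepta-O-benzyl-epicatechin 3-O-gallate; 9 5,7,3′,4′-tetra-O-benzyl-(+)-catechin
Product: 11 undeca-O-benzyl epicatechin 3-O-gallate-(4β→8)-catechin, via galloylated flavan-4-ylium ion 10 (not isolated)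
Conditions: 9 (4 equiv, excess recoverable), TMSOTf (0.1 equiv), CH2Cl2, −78 °C
Reagents that add atoms: none
Why: Lewis-acid-catalysed Friedel–Crafts interflavan coupling in which cation 10 should be attacked by C8, the most nucleophilic and least hindered position of 9, from the β-face anti to the C2 aryl and C3 galloyloxy groups (new C4 centre 3,4-trans), while the excess of 9 suppresses self-condensation of 6.

Step 7
Reactants: 11 undeca-O-benzyl epicatechin 3-O-gallate-(4β→8)-catechin
Product: 12 dibromo dimer carrying Br at C8 of the gallate unit and at C6 of the catechin unit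
Conditions: NBS (2.0 equiv), CH2Cl2, −78 → −20 °C, dark
Reagents that add atoms: N-bromosuccinimide O=C1CCC(=O)N1Br
Why: Electrophilic aromatic bromination (SEAr) in which the A-ring of the gallate unit reacts with the innate C8-over-C6 preference of benzylated flavan-3-ols, and its new bromine, meta to C6, deactivates that ring purely inductively, so the second equivalent should go to C6 of the still bromine-free A-ring of the catechin unit.

Step 8
Reactants: 7 6,8-dibromo-4β-(2-ethoxyethoxy)-hepta-O-benzyl-epicatechin 3-O-gallate; 12 dibromo dimer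
Product: 14 tetrabromo-octadeca-O-benzyl trimer with the 4β→6 and 4β→8 bonds, via dibromoflavan-4-ylium ion 13 (not isolated)
Conditions: 7 (1.3 equiv), TMSOTf (0.3 equiv), 4 Å MS, CH2Cl2, −40 → 0 °C
Reagents that add atoms: none
Why: TMSOTf activates the chelating 2-ethoxyethoxy group of 7, whose departure gives cation 13, a C4 benzylic cation delocalised into O1, 5-O and 7-O of its A-ring and shielded on the α-face by the gallate carbonyl oxygen; C6 of the A-ring of the gallate unit of 12 (the future middle unit) attacks it, and loss of the C6 proton restores aromaticity and regenerates the acid. The closest known reaction type is the Lewis-acid-mediated Friedel–Crafts interflavan coupling of 4-alkoxyflavan donors with halogen-capped flavan-3-ol acceptors, a type known for 4→8 and for 4→6 bonds. No ring is closed. The one new stereocentre, C4 of the upper unit of 14, is under substrate control: the α-face carries the C2 aryl group and the C3 ester, so the arene should enter from the β-face and the bond forms 3,4-trans (4β). The step needs site selectivity among the phloroglucinol positions and chemoselectivity against self-condensation; bromine occupies C6 and C8 of the donor, C8 of the gallate-unit A-ring and C6 of the catechin-unit A-ring of the acceptor, so the wanted C6–H is the only one left, the catechol and galloyl rings are far less nucleophilic, and O-alkylation of the free 3-OH is reversible under the acid. Product 14 has no free phloroglucinol C–H, so the coupling ends by itself and a slight excess of donor can be used.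

Step 9
Reactants: 14 tetrabromo-octadeca-O-benzyl trimer
Product: 15 CNP0112921.1
Conditions: H2 (1 atm), 20% Pd(OH)2/C, NaOAc (4.4 equiv), THF/MeOH/H2O, rt
Reagents that add atoms: none
Why: Heterogeneous catalytic hydrogenolysis should cleave all eighteen aryl benzyl ethers and hydrodehalogenate the four aryl bromides in one operation, while the acetate buffers the hydrogen bromide so that the acid-labile interflavan bonds, both gallate esters and all eight stereocentres are kept.

Compound list
1 | (−)-epicatechin, (2R,3R) | O[C@@H]1Cc2c(O)cc(O)cc2O[C@@H]1c1ccc(O)c(O)c1 | starting material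
2 | 5,7,3′,4′-tetra-O-benzyl-(−)-epicatechin, (2R,3R), free 3-OH | O[C@@H]1Cc2c(OCc3ccccc3)cc(OCc3ccccc3)cc2O[C@@H]1c1ccc(OCc2ccccc2)c(OCc2ccccc2)c1 | intermediate
3 | flavan-4-ylium ion of 2 (C4 cation, free 3-OH, C2 and C3 unchanged; not isolated) | O[C@@H]1[CH+]c2c(OCc3ccccc3)cc(OCc3ccccc3)cc2O[C@@H]1c1ccc(OCc2ccccc2)c(OCc2ccccc2)c1 | intermediate
4 | (2R,3R,4S)-4β-(2-ethoxyethoxy)-5,7,3′,4′-tetra-O-benzylepicatechin (3,4-trans, free 3-OH) | O[C@@H]1[C@@H](OCCOCC)c2c(OCc3ccccc3)cc(OCc3ccccc3)cc2O[C@@H]1c1ccc(OCc2ccccc2)c(OCc2ccccc2)c1 | intermediate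
5 | 3,4,5-tris(benzyloxy)benzoic acid (tri-O-benzylgallic acid) | O=C(O)c1cc(OCc2ccccc2)c(OCc2ccccc2)c(OCc2ccccc2)c1 | starting material
6 | (2R,3R,4S)-4β-(2-ethoxyethoxy)-hepta-O-benzyl-epicatechin 3-O-gallate (3,4-trans) | O=C(O[C@@H]1[C@@H](OCCOCC)c2c(OCc3ccccc3)cc(OCc3ccccc3)cc2O[C@@H]1c1ccc(OCc2ccccc2)c(OCc2ccccc2)c1)c1cc(OCc2ccccc2)c(OCc2ccccc2)c(OCc2ccccc2)c1 | intermediate
7 | 6,8-dibromo derivative of 6 (2R,3R,4S) | O=C(O[C@@H]1[C@@H](OCCOCC)c2c(OCc3ccccc3)c(Br)c(OCc3ccccc3)c(Br)c2O[C@@H]1c1ccc(OCc2ccccc2)c(OCc2ccccc2)c1)c1cc(OCc2ccccc2)c(OCc2ccccc2)c(OCc2ccccc2)c1 | intermediate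
8 | (+)-catechin, (2R,3S) | O[C@H]1Cc2c(O)cc(O)cc2O[C@@H]1c1ccc(O)c(O)c1 | starting material
9 | 5,7,3′,4′-tetra-O-benzyl-(+)-catechin, free 3-OH | O[C@H]1Cc2c(OCc3ccccc3)cc(OCc3ccccc3)cc2O[C@@H]1c1ccc(OCc2ccccc2)c(OCc2ccccc2)c1 | intermediate
10 | galloylated flavan-4-ylium ion from 6 (C4 cation, C2 and C3 unchanged; not isolated) | O=C(O[C@@H]1[CH+]c2c(OCc3ccccc3)cc(OCc3ccccc3)cc2O[C@@H]1c1ccc(OCc2ccccc2)c(OCc2ccccc2)c1)c1cc(OCc2ccccc2)c(OCc2ccccc2)c(OCc2ccccc2)c1 | intermediate
11 | undeca-O-benzyl epicatechin 3-O-gallate-(4β→8)-catechin, free 3-OH in the catechin unit | O=C(O[C@@H]1[C@@H](c2c(OCc3ccccc3)cc(OCc3ccccc3)c3c2O[C@H](c2ccc(OCc4ccccc4)c(OCc4ccccc4)c2)[C@@H](O)C3)c2c(OCc3ccccc3)cc(OCc3ccccc3)cc2O[C@@H]1c1ccc(OCc2ccccc2)c(OCc2ccccc2)c1)c1cc(OCc2ccccc2)c(OCc2ccccc2)c(OCc2ccccc2)c1 | intermediate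
12 | dibromo dimer: 11 with Br at C8 of the gallate unit and at C6 of the catechin unit | O=C(O[C@@H]1[C@@H](c2c(OCc3ccccc3)c(Br)c(OCc3ccccc3)c3c2O[C@H](c2ccc(OCc4ccccc4)c(OCc4ccccc4)c2)[C@@H](O)C3)c2c(OCc3ccccc3)cc(OCc3ccccc3)c(Br)c2O[C@@H]1c1ccc(OCc2ccccc2)c(OCc2ccccc2)c1)c1cc(OCc2ccccc2)c(OCc2ccccc2)c(OCc2ccccc2)c1 | intermediate
13 | 6,8-dibromoflavan-4-ylium ion from 7 (C4 cation; not isolated) | O=C(O[C@@H]1[CH+]c2c(OCc3ccccc3)c(Br)c(OCc3ccccc3)c(Br)c2O[C@@H]1c1ccc(OCc2ccccc2)c(OCc2ccccc2)c1)c1cc(OCc2ccccc2)c(OCc2ccccc2)c(OCc2ccccc2)c1 | intermediate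
14 | tetrabromo-octadeca-O-benzyl trimer: Br at C6 and C8 (upper), C8 (middle), C6 (lower); 4β→6 and 4β→8 bonds; free 3-OH in the lower unit | O=C(O[C@@H]1[C@@H](c2c(OCc3ccccc3)c(Br)c3c(c2OCc5ccccc5)[C@H](c2c(OCc4ccccc4)c(Br)c(OCc4ccccc4)c4c2O[C@H](c2ccc(OCc5ccccc5)c(OCc5ccccc5)c2)[C@@H](O)C4)[C@@H](OC(=O)c2cc(OCc4ccccc4)c(OCc4ccccc4)c(OCc4ccccc4)c2)[C@@H](c2ccc(OCc4ccccc4)c(OCc4ccccc4)c2)O3)c2c(OCc3ccccc3)c(Br)c(OCc3ccccc3)c(Br)c2O[C@@H]1c1ccc(OCc2ccccc2)c(OCc2ccccc2)c1)c1cc(OCc2ccccc2)c(OCc2ccccc2)c(OCc2ccccc2)c1 | intermediate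
15 | CNP0112921.1 | O=C(O[C@@H]1[C@@H](c2c(O)cc3c(c2O)[C@H](c2c(O)cc(O)c4c2O[C@H](c2ccc(O)c(O)c2)[C@@H](O)C4)[C@@H](OC(=O)c2cc(O)c(O)c(O)c2)[C@@H](c2ccc(O)c(O)c2)O3)c2c(O)cc(O)cc2O[C@@H]1c1ccc(O)c(O)c1)c1cc(O)c(O)c(O)c1 | target

Total step count: 9
Longest linear sequence: 7 steps (1, 2, 3, 6, 7, 8, 9)

Steps most likely to fail

**Step 8.**
What may go wrong: ionisation of the doubly brominated donor may be slow. Reversible capture of the cation by the liberated alcohol or by the free 3-OH of 12 may then outlast the lifetime of the cation. The cation would decay by loss of H3 or by acid-induced bromine transfer before the hindered C6 position attacks. The fallback changes the donor class from hard, reversible activation to soft, irreversible activation and sets out from 7. Exchange of the ether with 2-mercaptobenzothiazole and catalytic BF3·OEt2 in CH2Cl2 should give the 6,8-dibromo-4β-(benzothiazol-2-ylthio) donor F1. AgBF4 in THF/CH2Cl2 at 0 °C, with 12 present, should then ionise it through precipitation of the silver thiolate, a mode in which no alcohol is released. The same β-face C6 attack follows, and the sequence comes back to the route at 14.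

**Step 7.**
What may go wrong: site control may be lost. C6 of the gallate-unit A-ring may be brominated before the catechin-unit ring has reacted, or the bromine may be distributed unevenly over the two rings. In the fallback the first bromine is placed before the coupling, where only the C8 preference of a monomer is needed. It sets out from 6 and 9. NBS (1.0 equiv, CH2Cl2, −45 °C) on 6 should give the 8-bromo-4β-(2-ethoxyethoxy) donor F2. Its coupling with 9 (about 1.5 equiv, catalytic TMSOTf, CH2Cl2, −78 → −40 °C) should give the monobromo dimer F3. A further 1.0 equiv of NBS then meets only one bromine-free phloroglucinol ring and should brominate C6 of the catechin unit, and the sequence comes back to the route at 12.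

**Step 9.**
What may go wrong: hydrodebromination may stall at the di-ortho-substituted positions through bromide poisoning of the catalyst. The interflavan bonds may also undergo acid-induced cleavage once the phenols are free. The fallback separates the two reductions and sets out from 14. Homogeneous palladium-catalysed transfer hydrodehalogenation (Pd(OAc)2, SPhos, HCO2Na, DMF, 80 °C) spares benzyl ethers. It should give the bromine-free octadeca-O-benzyl trimer F4, which can be purified on silica. Halide-free hydrogenolysis (H2, Pd(OH)2/C, THF/MeOH/H2O, rt) then comes back to the route at 15.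

Further compounds
F1 | step 8 | 6,8-dibromo-4β-(benzothiazol-2-ylthio)-hepta-O-benzyl-epicatechin 3-O-gallate | O=C(O[C@@H]1[C@@H](Sc3nc4ccccc4s3)c2c(OCc3ccccc3)c(Br)c(OCc3ccccc3)c(Br)c2O[C@@H]1c1ccc(OCc2ccccc2)c(OCc2ccccc2)c1)c1cc(OCc2ccccc2)c(OCc2ccccc2)c(OCc2ccccc2)c1
F2 | step 7 | 8-bromo-4β-(2-ethoxyethoxy)-hepta-O-benzyl-epicatechin 3-O-gallate | O=C(O[C@@H]1[C@@H](OCCOCC)c2c(OCc3ccccc3)cc(OCc3ccccc3)c(Br)c2O[C@@H]1c1ccc(OCc2ccccc2)c(OCc2ccccc2)c1)c1cc(OCc2ccccc2)c(OCc2ccccc2)c(OCc2ccccc2)c1
F3 | step 7 | monobromo dimer: 11 with Br at C8 of the gallate unit only | O=C(O[C@@H]1[C@@H](c2c(OCc3ccccc3)cc(OCc3ccccc3)c3c2O[C@H](c2ccc(OCc4ccccc4)c(OCc4ccccc4)c2)[C@@H](O)C3)c2c(OCc3ccccc3)cc(OCc3ccccc3)c(Br)c2O[C@@H]1c1ccc(OCc2ccccc2)c(OCc2ccccc2)c1)c1cc(OCc2ccccc2)c(OCc2ccccc2)c(OCc2ccccc2)c1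
F4 | step 9 | bromine-free octadeca-O-benzyl trimer | O=C(O[C@@H]1[C@@H](c2c(OCc3ccccc3)cc3c(c2OCc5ccccc5)[C@H](c2c(OCc4ccccc4)cc(OCc4ccccc4)c4c2O[C@H](c2ccc(OCc5ccccc5)c(OCc5ccccc5)c2)[C@@H](O)C4)[C@@H](OC(=O)c2cc(OCc4ccccc4)c(OCc4ccccc4)c(OCc4ccccc4)c2)[C@@H](c2ccc(OCc4ccccc4)c(OCc4ccccc4)c2)O3)c2c(OCc3ccccc3)cc(OCc3ccccc3)cc2O[C@@H]1c1ccc(OCc2ccccc2)c(OCc2ccccc2)c1)c1cc(OCc2ccccc2)c(OCc2ccccc2)c(OCc2ccccc2)c1
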